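## Retrosynthetic overview

1. Numbering (drimane type): ring A = C1–C5, C10 (C3 carbinol, C4 CMe2); ring B = C5–C10 (C5=C6, C8 CHMe, C9 quaternary, C10 ring-fusion CH); C11 = OCH2. Endgame: the C8 CH–CH3 group comes from a C8 ketone (methylenation, hydrogenation), and the C3 carbinol is re-set by oxidation and axial-selective reduction.
2. Key disconnection C9–C11: Lewis-acid alkylation of a C8–C9 silyl enol ether with 7-(chloromethoxy)-6,8-dimethoxycoumarin (from isofraxidin). This joins the two halves and creates the quaternary C9.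
3. Enabling feature: C9 carries a methyl group and lies between C8 and C10 in ring B. The rest of ring B (C5=C6, sp3 C7 and C10) is exactly what a Birch reduction leaves from an ortho-cresol ring (O on C8, CH3 on C9). Ring B is therefore a masked 2-methylphenol: its Birch product is nucleophilic at C9 only, and the C10–C1 bond shields one face.
4. Ring order: benzene ring B is bought (3-bromo-2-methylphenol); ring A is closed onto it (C4–C5) by epoxide–arene Friedel–Crafts cyclisation of a Shi epoxide; ring B is then dearomatised (Birch); the coumarin rings are bought intact (isofraxidin).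
5. Stereochemical relay: Shi epoxide (temporary 3R) → C10 (Birch protonation) → C9 (key step, anti to C1) → C8 (hydrogenation anti to the axial 9-CH3) → C3 (3S, L-Selectride).

Key step: step 9

Remark: the D-fructose-derived Shi ketone is assumed to give the (R)-epoxide with R–CH=C(CH3)2 alkenes, and 3-bromo-2-methylphenol, 5-bromo-2-methylpent-2-ene and isofraxidin are taken as purchased.

## Route

Step 1
Reactants: 1 3-bromo-2-methylphenol
Product: 2 (3-bromo-2-methylphenoxy)triisopropylsilane
Conditions: TIPSCl, imidazole, DMF, rt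
Reagents that add atoms: chlorotriisopropylsilane, CC(C)[Si](Cl)(C(C)C)C(C)C
Why: Imidazole-mediated O-silylation of a phenol; the aryl TIPS ether should survive the Grignard, buffered Oxone, Lewis acid and Li/NH3 steps and later becomes the enol silyl group.

Step 2
Reactants: 2 (3-bromo-2-methylphenoxy)triisopropylsilane; 3 5-bromo-2-methylpent-2-ene
Product: 5 triisopropyl[2-methyl-3-(4-methylpent-3-en-1-yl)phenoxy]silane, via (4-methylpent-3-en-1-yl)magnesium bromide 4 (not isolated)
Conditions: 3, Mg, THF, 40 °C; then 2, PdCl2(dppf) (3 mol %), THF, 65 °C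
Reagents that add atoms: none
Why: Kumada–Corriu coupling of a primary alkyl Grignard reagent with an aryl bromide, in which the wide-bite-angle dppf ligand makes reductive elimination faster than β-hydride elimination.

Step 3
Reactants: 5 triisopropyl[2-methyl-3-(4-methylpent-3-en-1-yl)phenoxy]silane
Product: 6 {3-[2-((2R)-3,3-dimethyloxiran-2-yl)ethyl]-2-methylphenoxy}triisopropylsilane
Conditions: D-fructose-derived Shi ketone (0.3 equiv), Oxone, K2CO3, Bu4NHSO4, MeCN–DMM/aq. Na2B4O7–EDTA, 0 °C
Reagents that add atoms: Oxone (potassium peroxymonosulfate), [K+].[O-]S(=O)(=O)OO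
Why: Shi epoxidation: the chiral dioxirane transfers oxygen through a spiro transition state to one face of the trisubstituted alkene, which for R–CH=C(CH3)2 alkenes should give the (R)-epoxide, and the arene and silyl ether are inert.

Step 4
Reactants: 6 {3-[2-((2R)-3,3-dimethyloxiran-2-yl)ethyl]-2-methylphenoxy}triisopropylsilane
Product: 7 (2R)-1,1,5-trimethyl-6-[(triisopropylsilyl)oxy]-1,2,3,4-tetrahydronaphthalen-2-ol
Conditions: InBr3 (20 mol %), CH2Cl2, 0 °C → rt
Reagents that add atoms: none
Why: Lewis-acid epoxide–arene Friedel–Crafts cyclisation: the epoxide opens at its tertiary carbon (C4) and the arene carbon C5, para to the silyloxy group and the only free position ortho to the side chain, closes ring A (6-endo), while the C3–O bond is not broken so that the (R) centre is kept.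

Step 5
Reactants: 7 (2R)-1,1,5-trimethyl-6-[(triisopropylsilyl)oxy]-1,2,3,4-tetrahydronaphthalen-2-ol
Product: 8 (2R,4aR)-1,1,5-trimethyl-6-[(triisopropylsilyl)oxy]-1,2,3,4,4a,7-hexahydronaphthalen-2-ol (ring-fusion H cis to OH)
Conditions: Li, NH3(l)–THF, t-BuOH, −78 °C; solid NH4Cl
Reagents that add atoms: none
Why: Birch reduction of an aryl silyl ether to the 1-silyloxycyclohexa-1,4-diene: the oxygen on C8 and the alkyl group on C5 stay on sp2 carbons, the radical anion is protonated at C7 (free CH ortho to oxygen, whereas C6 is screened by the peri CMe2 group) and the dienyl anion at its central carbon C10, and this protonation should come axially on the ring-A half-chair that keeps the C3 oxygen equatorial, which places H-10 cis to the C3 oxygen (4aR), any 4aS epimer being a separable carbinol.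

Step 6
Reactants: 8 (2R,4aR)-1,1,5-trimethyl-6-[(triisopropylsilyl)oxy]-1,2,3,4,4a,7-hexahydronaphthalen-2-ol
Product: 9 tert-butyldimethyl{[(2R,4aR)-1,1,5-trimethyl-6-[(triisopropylsilyl)oxy]-1,2,3,4,4a,7-hexahydronaphthalen-2-yl]oxy}silane
Conditions: TBSOTf, 2,6-lutidine, CH2Cl2, −78 °C
Reagents that add atoms: tert-butyldimethylsilyl triflate, CC(C)(C)[Si](C)(C)OS(=O)(=O)C(F)(F)F
Why: Silylation with the silyl triflate and a hindered base protects the C3 hydroxyl for the Lewis-acid step without touching the triisopropylsilyl enol ether.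

Step 7
Reactants: 10 isofraxidin (7-hydroxy-6,8-dimethoxy-2H-chromen-2-one)
Product: 11 6,8-dimethoxy-7-[(methylsulfanyl)methoxy]-2H-chromen-2-one
Conditions: NaH, ClCH2SMe, NaI (cat.), DMF, 0 °C → rt
Reagents that add atoms: chloromethyl methyl sulfide, CSCCl
Why: Williamson etherification of the phenoxide with chloromethyl methyl sulfide gives the O,S-acetal, and the lactone is not attacked by the non-nucleophilic base.

Step 8
Reactants: 11 6,8-dimethoxy-7-[(methylsulfanyl)methoxy]-2H-chromen-2-one
Product: 12 7-(chloromethoxy)-6,8-dimethoxy-2H-chromen-2-one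
Conditions: SO2Cl2, CH2Cl2, 0 °C; evaporate, use crude
Reagents that add atoms: sulfuryl chloride, O=S(=O)(Cl)Cl
Why: Chlorinolysis of the O,S-acetal with sulfuryl chloride is the standard way to aryl chloromethyl ethers, the sulfide reacting faster than the coumarin ring.

Step 9
Reactants: 9 tert-butyldimethyl{[(2R,4aR)-1,1,5-trimethyl-6-[(triisopropylsilyl)oxy]-1,2,3,4,4a,7-hexahydronaphthalen-2-yl]oxy}silane; 12 7-(chloromethoxy)-6,8-dimethoxy-2H-chromen-2-one
Product: 13 7-{[(1R,6R,8aR)-6-[(tert-butyldimethylsilyl)oxy]-1,5,5-trimethyl-2-oxo-1,2,3,5,6,7,8,8a-octahydronaphthalen-1-yl]methoxy}-6,8-dimethoxy-2H-chromen-2-one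
Conditions: TiCl4, 2,6-di-tert-butyl-4-methylpyridine (cat.), CH2Cl2, −78 °C; aq. NaHCO3
Reagents that add atoms: none
Why: TiCl4 ionises 12 to the aryloxymethyl oxocarbenium ion, which is attacked by C9 of the tetrasubstituted silyl enol ether of 9, and chloride then takes the TIPS group from the silyloxycarbenium ion to leave the C8 ketone. The closest known reaction type is the Lewis-acid-mediated (Mukaiyama-type, SN1) alkylation of silyl enol ethers with α-chloro ethers and α-chloro sulfides, which is used to build quaternary α-carbons; no ring is closed. The new quaternary centre C9 is controlled by C10: ring B of 9 is a nearly flat cyclohexa-1,4-diene, the C10–C1 bond stands over its β face, and the electrophile should enter from the α face, cis to H-10, so that C11 is α and the C9 methyl β (1R in the name of 13). The step needs alkylation at C9 only, which the regiodefined enol ether from step 5 secures, since the trisubstituted C5=C6 bond is far less nucleophilic. It also needs C–C bond formation to outrun hydride transfer from the doubly allylic C7 and C10 positions (re-aromatisation) and proto-desilylation, which the high π-nucleophilicity of the enol ether, −78 °C and the hindered pyridine as acid scavenger should secure.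

Step 10
Reactants: 13 the C8 ketone from step 9
Product: 14 7-{[(1S,6R,8aR)-6-[(tert-butyldimethylsilyl)oxy]-1,5,5-trimethyl-2-methylidene-1,2,3,5,6,7,8,8a-octahydronaphthalen-1-yl]methoxy}-6,8-dimethoxy-2H-chromen-2-one
Conditions: Zn, CH2Br2, TiCl4, THF–CH2Cl2, 0 °C → rt
Reagents that add atoms: dibromomethane, BrCBr
Why: Takai–Lombardo methylenation: the non-basic Zn/Ti methylene reagent olefinates hindered, enolisable ketones without moving the β,γ-double bond into conjugation and does not attack the lactone.

Step 11
Reactants: 14 the exocyclic alkene from step 10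
Product: 15 7-{[(1R,2S,6R,8aR)-6-[(tert-butyldimethylsilyl)oxy]-1,2,5,5-tetramethyl-1,2,3,5,6,7,8,8a-octahydronaphthalen-1-yl]methoxy}-6,8-dimethoxy-2H-chromen-2-one
Conditions: H2 (1 atm), RhCl(PPh3)3 (10 mol %), benzene–EtOH, rt
Reagents that add atoms: none
Why: Homogeneous hydrogenation with Wilkinson's catalyst should reduce only the 1,1-disubstituted alkene (the trisubstituted C5=C6 bond and the coumarin C3=C4 bond stay), and hydrogen should add to the α face, anti to the axial C9 methyl group, to give the equatorial β-methyl group at C8 (2S in the name).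

Step 12
Reactants: 15 the silyl ether from step 11
Product: 16 7-{[(1R,2S,6R,8aR)-6-hydroxy-1,2,5,5-tetramethyl-1,2,3,5,6,7,8,8a-octahydronaphthalen-1-yl]methoxy}-6,8-dimethoxy-2H-chromen-2-one (C3 epimer of the target)
Conditions: HF·pyridine, pyridine–THF, 0 °C → rt
Reagents that add atoms: none
Why: Fluoride-mediated cleavage of the TBS ether under buffered conditions that spare the lactone, the aryl ether and the trisubstituted alkene.

Step 13
Reactants: 16 the C3-epimeric alcohol from step 12
Product: 17 7-{[(1R,2S,8aR)-1,2,5,5-tetramethyl-6-oxo-1,2,3,5,6,7,8,8a-octahydronaphthalen-1-yl]methoxy}-6,8-dimethoxy-2H-chromen-2-one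
Conditions: Dess–Martin periodinane, CH2Cl2, rt
Reagents that add atoms: none
Why: Dess–Martin oxidation of the secondary alcohol removes the temporary (R) centre at C3, and the ketone cannot move into conjugation because C4 is quaternary.

Step 14
Reactants: 17 the C3 ketone from step 13
Product: 18 7-{[(1R,2S,6S,8aR)-6-hydroxy-1,2,5,5-tetramethyl-1,2,3,5,6,7,8,8a-octahydronaphthalen-1-yl]methoxy}-6,8-dimethoxy-2H-chromen-2-one (target, CNP0110107.1)
Conditions: L-Selectride, THF, −78 °C; aq. NH4Cl
Reagents that add atoms: none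
Why: Reduction of a 2,2-dimethylcyclohexanone-type ketone with a bulky trialkylborohydride, which enters from the equatorial side and should give the axial alcohol; with H-10 axial on the α face the axial position at C3 is β, i.e. the (3S) carbinol, and at −78 °C the ketone should react much faster than the electron-rich coumarin.

## Compound list

1 | 3-bromo-2-methylphenol | Cc1c(O)cccc1Br | starting material
2 | (3-bromo-2-methylphenoxy)triisopropylsilane | Cc1c(O[Si](C(C)C)(C(C)C)C(C)C)cccc1Br | intermediate
3 | 5-bromo-2-methylpent-2-ene | CC(C)=CCCBr | starting material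
4 | (4-methylpent-3-en-1-yl)magnesium bromide | CC(C)=CCC[Mg]Br | intermediate (not isolated)
5 | triisopropyl[2-methyl-3-(4-methylpent-3-en-1-yl)phenoxy]silane | Cc1c(O[Si](C(C)C)(C(C)C)C(C)C)cccc1CCC=C(C)C | intermediate
6 | {3-[2-((2R)-3,3-dimethyloxiran-2-yl)ethyl]-2-methylphenoxy}triisopropylsilane | Cc1c(O[Si](C(C)C)(C(C)C)C(C)C)cccc1CC[C@H]1OC1(C)C | intermediate
7 | (2R)-1,1,5-trimethyl-6-[(triisopropylsilyl)oxy]-1,2,3,4-tetrahydronaphthalen-2-ol | Cc1c(O[Si](C(C)C)(C(C)C)C(C)C)ccc2c1CC[C@@H](O)C2(C)C | intermediate
8 | (2R,4aR)-1,1,5-trimethyl-6-[(triisopropylsilyl)oxy]-1,2,3,4,4a,7-hexahydronaphthalen-2-ol | CC1=C(O[Si](C(C)C)(C(C)C)C(C)C)CC=C2[C@H]1CC[C@@H](O)C2(C)C | intermediate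
9 | tert-butyldimethyl{[(2R,4aR)-1,1,5-trimethyl-6-[(triisopropylsilyl)oxy]-1,2,3,4,4a,7-hexahydronaphthalen-2-yl]oxy}silane | CC1=C(O[Si](C(C)C)(C(C)C)C(C)C)CC=C2[C@H]1CC[C@@H](O[Si](C)(C)C(C)(C)C)C2(C)C | intermediate
10 | isofraxidin (7-hydroxy-6,8-dimethoxy-2H-chromen-2-one) | COc1cc2ccc(=O)oc2c(OC)c1O | starting material
11 | 6,8-dimethoxy-7-[(methylsulfanyl)methoxy]-2H-chromen-2-one | COc1cc2ccc(=O)oc2c(OC)c1OCSC | intermediate
12 | 7-(chloromethoxy)-6,8-dimethoxy-2H-chromen-2-one | COc1cc2ccc(=O)oc2c(OC)c1OCCl | intermediate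
13 | 7-{[(1R,6R,8aR)-6-[(tert-butyldimethylsilyl)oxy]-1,5,5-trimethyl-2-oxo-1,2,3,5,6,7,8,8a-octahydronaphthalen-1-yl]methoxy}-6,8-dimethoxy-2H-chromen-2-one | COc1cc2ccc(=O)oc2c(OC)c1OC[C@@]1(C)[C@@H]2CC[C@@H](O[Si](C)(C)C(C)(C)C)C(C)(C)C2=CCC1=O | intermediate
14 | 7-{[(1S,6R,8aR)-6-[(tert-butyldimethylsilyl)oxy]-1,5,5-trimethyl-2-methylidene-1,2,3,5,6,7,8,8a-octahydronaphthalen-1-yl]methoxy}-6,8-dimethoxy-2H-chromen-2-one | COc1cc2ccc(=O)oc2c(OC)c1OC[C@@]1(C)[C@@H]2CC[C@@H](O[Si](C)(C)C(C)(C)C)C(C)(C)C2=CCC1=C | intermediate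
15 | 7-{[(1R,2S,6R,8aR)-6-[(tert-butyldimethylsilyl)oxy]-1,2,5,5-tetramethyl-1,2,3,5,6,7,8,8a-octahydronaphthalen-1-yl]methoxy}-6,8-dimethoxy-2H-chromen-2-one | COc1cc2ccc(=O)oc2c(OC)c1OC[C@@]1(C)[C@@H]2CC[C@@H](O[Si](C)(C)C(C)(C)C)C(C)(C)C2=CC[C@@H]1C | intermediate
16 | 7-{[(1R,2S,6R,8aR)-6-hydroxy-1,2,5,5-tetramethyl-1,2,3,5,6,7,8,8a-octahydronaphthalen-1-yl]methoxy}-6,8-dimethoxy-2H-chromen-2-one | COc1cc2ccc(=O)oc2c(OC)c1OC[C@@]1(C)[C@@H]2CC[C@@H](O)C(C)(C)C2=CC[C@@H]1C | intermediate
17 | 7-{[(1R,2S,8aR)-1,2,5,5-tetramethyl-6-oxo-1,2,3,5,6,7,8,8a-octahydronaphthalen-1-yl]methoxy}-6,8-dimethoxy-2H-chromen-2-one | COc1cc2ccc(=O)oc2c(OC)c1OC[C@@]1(C)[C@@H]2CCC(=O)C(C)(C)C2=CC[C@@H]1C | intermediate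
18 | 7-{[(1R,2S,6S,8aR)-6-hydroxy-1,2,5,5-tetramethyl-1,2,3,5,6,7,8,8a-octahydronaphthalen-1-yl]methoxy}-6,8-dimethoxy-2H-chromen-2-one | COc1cc2ccc(=O)oc2c(OC)c1OC[C@@]1(C)[C@@H]2CC[C@H](O)C(C)(C)C2=CC[C@@H]1C | target

## Step count and risks

Total steps: 14. Longest linear sequence: 12 steps (steps 1–6 and 9–14); the coumarin branch (steps 7–8) joins at step 9.

Steps most likely to fail:

Step 5 (Birch reduction). The protonation of the dienyl anion at C10 may take place on both faces, and part of the first protonation may go to C6, which puts the second hydrogen on C9. The facial preference rests on a conformational model for a ring that carries a gem-dimethyl group next to the controlling carbinol, so it is the least secure stereochemical step. Fallback: stereochemical purity at C10 is then secured by separation and recycling instead of by the selectivity of the protonation. The fallback sets out from the crude product obtained from 7. The unwanted epimer (2R,4aS)-1,1,5-trimethyl-6-[(triisopropylsilyl)oxy]-1,2,3,4,4a,7-hexahydronaphthalen-2-ol F1 is separated from 8 on triethylamine-deactivated silica and dehydrogenated with DDQ (benzene, rt). This re-aromatises the cyclohexa-1,4-diene and comes back to the route at 7 for another reduction.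

Step 9 (key alkylation). Hydride transfer from the doubly allylic C7/C10 positions of 9 to the oxocarbenium ion (re-aromatisation), proto-desilylation, or slow ionisation of the aryl chloromethyl ether may take over. Fallback: C11 is introduced as formaldehyde and the aryl ether bond is made afterwards, setting out from 9. TiCl4-mediated Mukaiyama hydroxymethylation with monomeric formaldehyde (CH2Cl2, −78 °C) should give, with the same facial control, (1R,6R,8aR)-6-[(tert-butyldimethylsilyl)oxy]-1-(hydroxymethyl)-1,5,5-trimethyl-3,5,6,7,8,8a-hexahydronaphthalen-2(1H)-one F2. This is converted with Tf2O and 2,6-lutidine at −78 °C into [(1R,6R,8aR)-6-[(tert-butyldimethylsilyl)oxy]-1,5,5-trimethyl-2-oxo-1,2,3,5,6,7,8,8a-octahydronaphthalen-1-yl]methyl trifluoromethanesulfonate F3. The triflate is displaced by the caesium phenoxide of isofraxidin 10 (Cs2CO3, DMF, 0 °C → rt), which comes back to the route at 13.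

Step 14 (L-Selectride reduction). Conjugate reduction or opening of the coumarin lactone by the borohydride may compete, and the equatorial approach may be less favoured than in saturated 4,4-dimethyl-3-ketones because C5 is sp2. Fallback: substrate control is replaced by reagent control, setting out from 17. CBS reduction with (R)-2-methyl-CBS-oxazaborolidine and catecholborane (toluene, −78 °C) reduces only the ketone and should give the (3S) carbinol, with the quaternary C4 acting as the large group. It comes back to the route at 18 and makes no new compound.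

Further compounds
F1 | step 5 | (2R,4aS)-1,1,5-trimethyl-6-[(triisopropylsilyl)oxy]-1,2,3,4,4a,7-hexahydronaphthalen-2-ol | CC1=C(O[Si](C(C)C)(C(C)C)C(C)C)CC=C2[C@@H]1CC[C@@H](O)C2(C)C
F2 | step 9 | (1R,6R,8aR)-6-[(tert-butyldimethylsilyl)oxy]-1-(hydroxymethyl)-1,5,5-trimethyl-3,5,6,7,8,8a-hexahydronaphthalen-2(1H)-one | OC[C@@]1(C)[C@@H]2CC[C@@H](O[Si](C)(C)C(C)(C)C)C(C)(C)C2=CCC1=O
F3 | step 9 | [(1R,6R,8aR)-6-[(tert-butyldimethylsilyl)oxy]-1,5,5-trimethyl-2-oxo-1,2,3,5,6,7,8,8a-octahydronaphthalen-1-yl]methyl trifluoromethanesulfonate | O=S(=O)(OC[C@@]1(C)[C@@H]2CC[C@@H](O[Si](C)(C)C(C)(C)C)C(C)(C)C2=CCC1=O)C(F)(F)F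
F0 | step 14 | none | none
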